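**Retrosynthetic overview**

1. The target is the head-to-head, endo [4+2] homodimer of a single C15 monomer, 7-hydroxy-8-methoxy-3-[(E)-3-methylbuta-1,3-dienyl]coumarin. Cleaving the C1–C2 and C5–C6 bonds of the cyclohex-3-ene ring (C1 = quaternary carbon, C2 = CH bearing a coumarin, C3=C4 with the 4-methyl, C5 and C6 = CH2) returns two identical dienes, handled as their silyl ethers.
2. Enabling feature: the ring double bond C3=C4 sits between the aryl-bearing C2 and C5, which is the retron of a 1-aryl-3-methylbutadiene. C1 (methyl plus (E)-2-arylvinyl arm) and C6 are the two carbons of the isopropenyl group of a second dienyl-coumarin carrying the same 7-hydroxy-8-methoxycoumarin-3-yl unit. The cis relation of the C2 coumarin and the C1 arm is the endo signature.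
3. The diene comes from a 3-bromocoumarin by Heck coupling with 2-methylbut-3-en-2-ol and dehydration; the bromide from 7-hydroxy-8-methoxycoumarin (silylation, C3 bromination); the coumarin from 2-methoxyresorcinol and ethyl propiolate.
4. Ring order: the pyranone ring of the coumarin first (step 1), the cyclohexene ring last (step 6, both stereocentres), then desilylation.

Key step: step 6

Remark: the sense of induction of the chiral anion in step 6 cannot be predicted with certainty; the route is written for whichever antipode of the anion gives the (1R,2R) product, both antipodes being accessible from (R)- or (S)-BINOL.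

Anion A− (used in step 6) is the imidodiphosphorimidate (IDPi) anion [(ArO)2P(=NSO2CF3)]2N−, in which each (ArO)2 unit is 3,3′-bis[3,5-bis(trifluoromethyl)phenyl]-1,1′-bi-2-naphtholate of the required handedness. Its 2,4,6-tri(p-tolyl)pyrylium salt is made beforehand by salt metathesis of the pyrylium tetrafluoroborate with Na+ A−.

**Step 1**
Reactants: 1 2-methoxyresorcinol (2-methoxybenzene-1,3-diol); 2 ethyl propiolate
Product: 4 7-hydroxy-8-methoxycoumarin, via Z-cinnamate ester 3 (not isolated)
Conditions: Pd(OAc)2 (3 mol %), CF3CO2H/CH2Cl2, 0 °C to rt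
Reagents that add atoms: none
Why: Electrophilic palladation of the electron-rich arene at C4 (ortho to one OH, para to the other; the two open positions are equivalent) and trans-hydroarylation of the alkyne give the Z-cinnamate, which lactonises onto the neighbouring OH (palladium-catalysed alkyne hydroarylation, the alkyne variant of the Pechmann coumarin synthesis).

**Step 2**
Reactants: 4 7-hydroxy-8-methoxycoumarin
Product: 5 8-methoxy-7-(triisopropylsilyloxy)coumarin
Conditions: TIPSCl, imidazole, DMF, rt
Reagents that add atoms: triisopropylsilyl chloride, CC(C)[Si](Cl)(C(C)C)C(C)C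
Why: Silylation of the only free phenol; the bulky silyl ether keeps the 7-oxygen a donor, survives amine bases, palladium and photoredox conditions, and is removed at the end by fluoride.

**Step 3**
Reactants: 5 8-methoxy-7-(triisopropylsilyloxy)coumarin
Product: 6 3-bromo-8-methoxy-7-(triisopropylsilyloxy)coumarin
Conditions: N-bromosuccinimide (1.05 equiv), MeCN, 0 °C to rt, dark
Reagents that add atoms: N-bromosuccinimide, O=C1CCC(=O)N1Br
Why: C3 is the β-carbon of a vinylogous aryl enol ether (the 7-oxygen is para to C4a), so electrophilic bromine attacks C3, the C4 cation is stabilised by the 7-oxygen and loss of the C3 proton restores the pyranone (electrophilic vinylic substitution, as in the 3-halogenation of 7-alkoxy- and 7-aminocoumarins); the silyl group shields ring carbon C6.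

**Step 4**
Reactants: 6 3-bromo-8-methoxy-7-(triisopropylsilyloxy)coumarin; 7 2-methylbut-3-en-2-ol
Product: 8 3-[(E)-3-hydroxy-3-methylbut-1-en-1-yl]-8-methoxy-7-(triisopropylsilyloxy)coumarin
Conditions: Pd(OAc)2 (5 mol %), P(o-tol)3 (10 mol %), Et3N, DMF, 80–90 °C
Reagents that add atoms: none
Why: Mizoroki–Heck reaction: zerovalent palladium inserts into the C3–Br bond, the terminal alkene inserts syn at its CH2 end, and syn β-hydride elimination can only occur towards the coumarin side (the carbinol carbon has no hydrogen), which should give the E-alkene.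

**Step 5**
Reactants: 8 3-[(E)-3-hydroxy-3-methylbut-1-en-1-yl]-8-methoxy-7-(triisopropylsilyloxy)coumarin
Product: 10 8-methoxy-3-[(E)-3-methylbuta-1,3-dien-1-yl]-7-(triisopropylsilyloxy)coumarin, via tertiary allylic mesylate 9 (not isolated)
Conditions: MsCl, Et3N (excess), CH2Cl2, −10 °C to rt; product kept cold with BHT and used at once
Reagents that add atoms: none
Why: The tertiary allylic mesylate ionises readily and loses a methyl proton to Et3N (E1/E2 dehydration); only methyl hydrogens are available, so only the conjugated 1,3-diene can form and the E-alkene is untouched.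

**Step 6**
Reactants: 10 8-methoxy-3-[(E)-3-methylbuta-1,3-dien-1-yl]-7-(triisopropylsilyloxy)coumarin (two molecules)
Product: 11 8-methoxy-3-[(E)-2-[(1R,2R)-2-{8-methoxy-2-oxo-7-(triisopropylsilyloxy)-2H-chromen-3-yl}-1,4-dimethylcyclohex-3-en-1-yl]ethenyl]-7-(triisopropylsilyloxy)coumarin
Conditions: 2,4,6-tri(p-tolyl)pyrylium salt of anion A− (3 mol %), CH2Cl2 (0.3 M), −40 °C, 450 nm LEDs, argon
Reagents that add atoms: none
Why: Proposed new method: the excited pyrylium cation oxidises 10 (an electron-rich 1-aryl diene) to its radical cation, which stays ion-paired with the chiral anion A−; its least hindered, spin-bearing terminal CH2 bonds to the terminal CH2 of a neutral s-cis molecule of 10 (future C5–C6 bond), the resulting symmetric bis-allyl radical cation closes the second bond between the aryl-bearing allyl terminus and the methyl-bearing allyl terminus (future C1–C2 bond), and back electron transfer from the pyranyl radical or chain transfer to 10 releases neutral 11. The closest known reaction types are the hole-catalysed (aminium salt or photoredox) Diels–Alder reaction of electron-rich styrenes with dienes, its enantioselective counteranion-directed variants with chiral phosphoramide-type and IDPi anions, and the thermal Diels–Alder dimerisation of 1-aryl-3-methylbutadienes; new here is chiral-anion control of a homodimerisation in which one dienyl-coumarin serves as both diene and dienophile. The cyclohexene ring closes by an intermolecular, stepwise [4+2] cycloaddition (6-ring closure of the distonic intermediate; a vinylcyclobutane from competing 4-ring closure should re-open and funnel to the same cyclohexene under hole catalysis). The relative configuration (C2 coumarin cis to the C1 arylvinyl arm, C1 methyl trans) is set by the endo-type, face-to-face arrangement of the two aryl-allyl units in the ring-closing transition state, and the absolute configuration of C1 and C2 (both R) by the chiral anion, which blocks one face of the ion-paired methyl-bearing allyl terminus. The step needs head-to-head regioselectivity, periselectivity for the isopropenyl C=C over the internal alkene and the coumarin C3=C4 bond, and endo selectivity: the 1-aryl/3-methyl pattern makes the unsubstituted CH2 termini the sites of first bonding (ortho/para rule, most stabilised bis-allyl intermediate), the 1,1-disubstituted terminal alkene is the only unhindered 2π unit, and the low temperature switches off the racemic thermal dimerisation.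

**Step 7**
Reactants: 11 bis-silyl ether of the target
Product: 12 7-hydroxy-3-[(E)-2-[(1R,2R)-2-(7-hydroxy-8-methoxy-2-oxo-2H-chromen-3-yl)-1,4-dimethylcyclohex-3-en-1-yl]ethenyl]-8-methoxy-2H-chromen-2-one (target)
Conditions: Bu4NF (2.2 equiv), AcOH (2.5 equiv), THF, 0 °C
Reagents that add atoms: none
Why: Fluoride attacks silicon and expels the acidic 7-hydroxycoumarin as a good leaving group (silyl ether cleavage); the acetic acid buffer should leave the lactones, the alkenes and both stereocentres (C1 quaternary, C2 not acidic) untouched.

**Compound list**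

1 | 2-methoxyresorcinol (2-methoxybenzene-1,3-diol) | COc1c(O)cccc1O | starting material
2 | ethyl propiolate | CCOC(=O)C#C | starting material
3 | ethyl (Z)-3-(2,4-dihydroxy-3-methoxyphenyl)prop-2-enoate | CCOC(=O)/C=C\c1ccc(O)c(OC)c1O | intermediate
4 | 7-hydroxy-8-methoxycoumarin | COc1c(O)ccc2ccc(=O)oc12 | intermediate
5 | 8-methoxy-7-(triisopropylsilyloxy)coumarin | COc1c(O[Si](C(C)C)(C(C)C)C(C)C)ccc2ccc(=O)oc12 | intermediate
6 | 3-bromo-8-methoxy-7-(triisopropylsilyloxy)coumarin | COc1c(O[Si](C(C)C)(C(C)C)C(C)C)ccc2cc(Br)c(=O)oc12 | intermediate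
7 | 2-methylbut-3-en-2-ol | C=CC(C)(C)O | starting material
8 | 3-[(E)-3-hydroxy-3-methylbut-1-en-1-yl]-8-methoxy-7-(triisopropylsilyloxy)coumarin | COc1c(O[Si](C(C)C)(C(C)C)C(C)C)ccc2cc(/C=C/C(C)(C)O)c(=O)oc12 | intermediate
9 | (E)-4-[8-methoxy-2-oxo-7-(triisopropylsilyloxy)-2H-chromen-3-yl]-2-methylbut-3-en-2-yl methanesulfonate | COc1c(O[Si](C(C)C)(C(C)C)C(C)C)ccc2cc(/C=C/C(C)(C)OS(C)(=O)=O)c(=O)oc12 | intermediate
10 | 8-methoxy-3-[(E)-3-methylbuta-1,3-dien-1-yl]-7-(triisopropylsilyloxy)coumarin | COc1c(O[Si](C(C)C)(C(C)C)C(C)C)ccc2cc(/C=C/C(C)=C)c(=O)oc12 | intermediate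
11 | 8-methoxy-3-[(E)-2-[(1R,2R)-2-{8-methoxy-2-oxo-7-(triisopropylsilyloxy)-2H-chromen-3-yl}-1,4-dimethylcyclohex-3-en-1-yl]ethenyl]-7-(triisopropylsilyloxy)coumarin | COc1c(O[Si](C(C)C)(C(C)C)C(C)C)ccc2cc(/C=C/[C@@]3(C)CCC(C)=C[C@H]3c3cc4ccc(O[Si](C(C)C)(C(C)C)C(C)C)c(OC)c4oc3=O)c(=O)oc12 | intermediate
12 | 7-hydroxy-3-[(E)-2-[(1R,2R)-2-(7-hydroxy-8-methoxy-2-oxo-2H-chromen-3-yl)-1,4-dimethylcyclohex-3-en-1-yl]ethenyl]-8-methoxy-2H-chromen-2-one | COc1c(O)ccc2cc(/C=C/[C@@]3(C)CCC(C)=C[C@H]3c3cc4ccc(O)c(OC)c4oc3=O)c(=O)oc12 | target

**Count**

Total steps: 7. Longest linear sequence: 7 steps (1 to 12).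

**Steps most likely to fail**

Step 6 (proposed new method). What may go wrong: insufficient facial control by the remote chiral anion, diversion of the radical cation into [2+2] adducts or oligomers, or poor endo/exo discrimination. Fallback with known chemistry, a catalytic enantioselective cross Diels–Alder reaction that forms the same two bonds: it sets out from 10 and comes back at 11. Diene 10 and purchased methacrolein react under a chiral cationic oxazaborolidinium Lewis acid, (S)-3,3-diphenyl-1-(o-tolyl)tetrahydro-1H,3H-pyrrolo[1,2-c][1,3,2]oxazaborole protonated by Tf2NH (10–20 mol %, CH2Cl2, −78 to −40 °C; antipode if the facial sense requires). Ortho/para regiochemistry and formyl-endo addition should give (1S,2R)-2-[8-methoxy-2-oxo-7-(triisopropylsilyloxy)-2H-chromen-3-yl]-1,4-dimethylcyclohex-3-ene-1-carbaldehyde F1, whose α-quaternary aldehyde cannot epimerise. Wittig methylenation (Ph3PCH3Br, KOtBu, THF, 0 °C) gives 3-[(1R,6R)-6-ethenyl-3,6-dimethylcyclohex-2-en-1-yl]-8-methoxy-7-(triisopropylsilyloxy)coumarin F2. Heck coupling of F2 with bromide 6 (Pd(OAc)2, P(o-tol)3, Et3N, DMF, 90 °C; β-hydride elimination is possible only towards the coumarin, hence E) returns to 11.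

Step 3. What may go wrong: poor regioselectivity of electrophilic bromination, with attack on ring carbons C6 or C5 of the oxygenated benzene ring competing with C3. Fallback, halogenation by deprotonation instead of electrophilic attack: it sets out from 5 and comes back at 8. Directed zincation of the most acidic vinylic C3–H of 5 with TMPZnCl·LiCl (THF, rt) gives chloro[8-methoxy-2-oxo-7-(triisopropylsilyloxy)-2H-chromen-3-yl]zinc F3. Iodination in the same flask (I2, THF, 0 °C) gives 3-iodo-8-methoxy-7-(triisopropylsilyloxy)coumarin F4. Heck coupling of F4 with 7 under the conditions of step 4 returns to 8.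

Step 5. What may go wrong: the ionised tertiary allylic system may be captured by chloride, oligomerise cationically, or the sensitive diene may dimerise thermally in racemic form during isolation. Fallback, installation of the complete dienyl unit by cross-coupling so that no alcohol is dehydrated: it sets out from 6 and comes back at 10. Hydroboration of purchased 2-methylbut-1-en-3-yne with pinacolborane (Cp2Zr(H)Cl cat., Et3N, 60 °C) gives 4,4,5,5-tetramethyl-2-[(E)-3-methylbuta-1,3-dien-1-yl]-1,3,2-dioxaborolane F5. Suzuki–Miyaura coupling of F5 with 6 (Pd(dppf)Cl2, K3PO4, dioxane/H2O, 50 °C) gives 10 directly.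

**Further compounds**

F1 | step 6 | (1S,2R)-2-[8-methoxy-2-oxo-7-(triisopropylsilyloxy)-2H-chromen-3-yl]-1,4-dimethylcyclohex-3-ene-1-carbaldehyde | O=C[C@@]1(C)CCC(C)=C[C@H]1c1cc2ccc(O[Si](C(C)C)(C(C)C)C(C)C)c(OC)c2oc1=O
F2 | step 6 | 3-[(1R,6R)-6-ethenyl-3,6-dimethylcyclohex-2-en-1-yl]-8-methoxy-7-(triisopropylsilyloxy)coumarin | C=C[C@@]1(C)CCC(C)=C[C@H]1c1cc2ccc(O[Si](C(C)C)(C(C)C)C(C)C)c(OC)c2oc1=O
F3 | step 3 | chloro[8-methoxy-2-oxo-7-(triisopropylsilyloxy)-2H-chromen-3-yl]zinc | COc1c(O[Si](C(C)C)(C(C)C)C(C)C)ccc2cc([Zn]Cl)c(=O)oc12
F4 | step 3 | 3-iodo-8-methoxy-7-(triisopropylsilyloxy)coumarin | COc1c(O[Si](C(C)C)(C(C)C)C(C)C)ccc2cc(I)c(=O)oc12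
F5 | step 5 | 4,4,5,5-tetramethyl-2-[(E)-3-methylbuta-1,3-dien-1-yl]-1,3,2-dioxaborolane | CC(=C)/C=C/B1OC(C)(C)C(C)(C)O1
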